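## Retrosynthetic overview

1. Target ⇐ selective C8 angeloylation ⇐ anti-dihydroxylation of C8=C9 ⇐ C7 angelate ⇐ catalyst-controlled reduction of longipina-2,8-diene-1,7-dione; both angelates are delivered from one batch of angelic 2,4,6-trichlorobenzoic anhydride.
2. Key disconnection C4–C10 (cyclobutane, formed last): a himachalyl-type tertiary allylic cation at C10 is captured by the C3=C4 π-bond, held as a silyl dienol ether. This is the longipinyl closure of the presumed biosynthesis.
3. The cation precursor is an oxygen-bridged cis-himachalane (6/7 bicycle) made by a cationic (4+3) annulation: a terpinyl-type C6 cation from ring-opened car-3-en-5-one plus 2-methylfuran (C7–C10, the C10 methyl and the C7 oxygen).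
4. The six-membered ring, the C5 stereocentre, the C3 methyl, the gem-dimethyl C6 and the C1 carbonyl come from (+)-3-carene after one allylic oxidation.
5. Ring order: six (chiral pool) → seven (C6–C7, then C10–C11) → four (C4–C10); oxygens at C7 from the furan, at C8/C9 from OsO4.

Numbering: longipinane numbering throughout (C1 carbonyl, C2=C3(Me), bridgeheads C4 and C11, cyclobutane carbons C5 and C10, C6 = CMe2, C7–C9). "4,10-seco" means the C4–C10 bond is not yet formed. "C4 side" and "C11 side" are the two faces of the C6–C9 chain.

Assumption: the (4+3) adduct 6 is the cis-fused isomer with the oxygen bridge anti to the cyclohexenone; steps 4 and 5 reset C7, so the bridge face is not critical.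

## Route

Step 1
Reactants: 1 (+)-3-carene
Product: 2 car-3-en-5-one
Conditions: t-BuOOH (70% aq, 5 equiv), Rh2(C6H10NO)4 (dirhodium tetracaprolactamate, 0.5 mol %), K2CO3 (0.5 equiv), CH2Cl2, rt
Reagents that add atoms: tert-butyl hydroperoxide, CC(C)(C)OO
Why: Radical allylic C–H oxidation (Kharasch-type, tert-butylperoxyl pathway) at the ring methylene next to the less substituted alkene carbon gives the conjugated enone, as in the pinene-to-verbenone oxidation; the two cyclopropane stereocentres are untouched.

Step 2
Reactants: 2 car-3-en-5-one; 3 2-methylfuran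
Product: 6 the (4+3) adduct 7,10-epoxy-4,10-secolongipina-2,8-dien-1-one, via silyloxydienyl cation 4 (not isolated), via furanium ion 5 (not isolated)
Conditions: 3 (5 equiv), Me3SiOTf (20 mol %), CH2Cl2, −78 → −40 °C
Reagents that add atoms: 2-methylfuran, Cc1ccco1
Why: Proposed new method: O-silylation of the enone triggers homo-conjugate heterolysis of the cyclopropane C6–C11 bond (as when HBr opens carone) to the tertiary cation 4 carrying a 2-silyloxydiene; 2-methylfuran attacks through its free α-carbon, and the furanium ion 5 is trapped at its methyl-bearing carbon by the tethered silyl enol ether through a six-membered chair before it can lose a proton, with the bulky C6 pseudo-equatorial and the new C11–C10 bond formed axially so that the ring fusion is cis (C7, C10 and C11 are set here, C5 comes from carene); the closest known reactions are the Lewis-acid (4+3) annulation of donor–acceptor cyclopropanes with dienes and the stepwise oxyallyl–furan (4+3) cycloaddition.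

Step 3
Reactants: 6 the (4+3) adduct
Product: 9 7-hydroxylongipina-2,8-dien-1-one (hydroxyl on the C11 side), via linear silyl dienol ether 7 (not isolated), via tricyclic silyl ether 8 (not isolated)
Conditions: Et3N (1.3 equiv), Me3SiOTf (1.2 equiv), CH2Cl2, 0 °C; then Me3SiOTf (0.3 equiv), −78 → −30 °C; 1 M HCl, THF, 0 °C
Reagents that add atoms: none
Why: Proposed new method: soft enolisation gives the linear dienol ether 7 because the C11–H is pseudo-equatorial and an α′-enol ether could not expel the poorly aligned bridging oxygen (as in 8-oxabicyclo[3.2.1]octan-3-one enolates); silylation of the bridging oxygen then ionises the tertiary allylic C10–O bond to a himachalyl-type cation, which is captured 1,3-syn by the C3=C4 π-bond (vinylogous Mukaiyama / Reetz-type tert-alkylation, the cation–olefin closure himachalyl → longipinyl), the oxocarbenium collapsing to the enone and returning Me3SiOTf; C4 and C10 can form only in the bridged geometry dictated by C5 and C11, and C7 keeps its configuration.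

Step 4
Reactants: 9 7-hydroxylongipina-2,8-dien-1-one (C11-side hydroxyl)
Product: 10 longipina-2,8-diene-1,7-dione
Conditions: Dess–Martin periodinane (1.3 equiv), CH2Cl2, rt
Reagents that add atoms: none
Why: Dess–Martin oxidation of the hindered allylic alcohol to the enone; it erases the C7 centre, so either bridge epimer of 6 converges on 10.

Step 5
Reactants: 10 longipina-2,8-diene-1,7-dione
Product: 13 7-hydroxylongipina-2,8-dien-1-one (hydroxyl on the C4 side), via exocyclic silyl dienol ether 11 (not isolated), via catechol borate 12 (not isolated)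
Conditions: t-BuMe2SiOTf (1.2 equiv), Et3N (1.5 equiv), CH2Cl2, 0 °C, evaporate; (S)-1-methyl-3,3-diphenyltetrahydro-1H,3H-pyrrolo[1,2-c][1,3,2]oxazaborole (0.2 equiv), catecholborane (1.5 equiv), PhMe, −78 °C; 1 M HCl, THF, 0 °C
Reagents that add atoms: none
Why: The C1 enone is masked in the flask as its exocyclic silyl dienol ether (only the C3 methyl can be deprotonated because the α′ and γ ring positions are bridgeheads, and the C7 enone has no enolisable hydrogen), so the Corey–Bakshi–Shibata reduction acts on C7 alone; with the quaternary C6 flank taken as the large group, the (S)-catalyst delivers hydride to the face that leaves the hydroxyl on the C4 side, the core being too remote to bias the reduction, and acid work-up returns the C1 enone.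

Step 6
Reactants: 14 angelic acid
Product: 15 angelic 2,4,6-trichlorobenzoic anhydride
Conditions: 14 (1.0 equiv), 2,4,6-Cl3C6H2COCl (1.0 equiv), Et3N (1.0 equiv), PhMe, 0 °C → rt, 1 h; filter under Ar; kept as a 0.5 M PhMe solution at −20 °C (one batch, about 4.5 equiv relative to 13)
Reagents that add atoms: 2,4,6-trichlorobenzoyl chloride, O=C(Cl)c1c(Cl)cc(Cl)cc1Cl
Why: Yamaguchi activation, in which triethylammonium angelate is acylated by the hindered aroyl chloride at room temperature without a nucleophilic catalyst so that the Z-alkene is kept, and the filtered solution serves both esterifications (any disproportionation on standing gives angelic anhydride, itself an angeloyl donor); no stereocentre is involved.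

Step 7
Reactants: 13 7-hydroxylongipina-2,8-dien-1-one (C4-side hydroxyl); 15 angelic 2,4,6-trichlorobenzoic anhydride
Product: 16 7-angeloyloxylongipina-2,8-dien-1-one
Conditions: 15 (3 equiv, 0.5 M in PhMe), PhMe, 80 °C
Reagents that add atoms: angelic 2,4,6-trichlorobenzoic anhydride, C/C=C(/C)C(=O)OC(=O)c1c(Cl)cc(Cl)cc1Cl
Why: Yamaguchi-type mixed-anhydride esterification without a nucleophilic catalyst, in which the alcohol attacks the angeloyl carbonyl because the aroyl carbonyl is shielded by two ortho chlorines; this is the mild way to angelates that avoids Z→E isomerisation to the tiglate, and no stereocentre is affected.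

Step 8
Reactants: 16 7-angeloyloxylongipina-2,8-dien-1-one
Product: 17 7-angeloyloxy-8,9-dihydroxylongipin-2-en-1-one
Conditions: OsO4 (5 mol %), N-methylmorpholine N-oxide (1.5 equiv), acetone–H2O 4:1, rt
Reagents that add atoms: osmium tetroxide, O=[Os](=O)(=O)=O; N-methylmorpholine N-oxide, C[N+]1([O-])CCOCC1; water, O
Why: Upjohn dihydroxylation of the only electron-rich cis-disubstituted alkene (the enone and angelate alkenes are electron-poor); OsO4 adds anti to the allylic C7 ester (Kishi's empirical rule), i.e. from the C11 side, setting C8 and C9 cis to each other and trans to the C7 ester.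

Step 9
Reactants: 17 7-angeloyloxy-8,9-dihydroxylongipin-2-en-1-one; 15 angelic 2,4,6-trichlorobenzoic anhydride
Product: 18 7,8-bis(angeloyloxy)-9-hydroxylongipin-2-en-1-one (CNP0256888.1)
Conditions: 15 (1.3 equiv, 0.5 M in PhMe), PhMe, 60 °C
Reagents that add atoms: angelic 2,4,6-trichlorobenzoic anhydride, C/C=C(/C)C(=O)OC(=O)c1c(Cl)cc(Cl)cc1Cl
Why: Mixed-anhydride mono-esterification of the cis-diol at C8; the C9 hydroxyl is neopentylic (next to the quaternary C10) and reacts more slowly, and a small excess of the anhydride without nucleophilic catalyst limits over-acylation and acyl migration.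

## Compound list

1 | (+)-3-carene, (1S,6R)-3,7,7-trimethylbicyclo[4.1.0]hept-3-ene | CC1=CC[C@@H]2[C@H](C1)C2(C)C | starting material
2 | car-3-en-5-one, (1R,6S)-4,7,7-trimethylbicyclo[4.1.0]hept-3-en-2-one | CC1=CC(=O)[C@@H]2[C@H](C1)C2(C)C | intermediate
3 | 2-methylfuran | Cc1ccco1 | starting material
4 | 2-[5-methyl-3-(trimethylsilyloxy)cyclohexa-2,4-dien-1-yl]propan-2-ylium, ring stereocentre as in 2 | C[C+](C)[C@H]1CC(C)=CC(O[Si](C)(C)C)=C1 | intermediate
5 | 2H-furanium adduct of 4 and 3 (new C6–C7 bond, cation at the methyl-bearing C10) | CC1=[O+][C@@H](C=C1)C(C)(C)[C@H]2CC(C)=CC(O[Si](C)(C)C)=C2 | intermediate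
6 | 7,10-epoxy-4,10-secolongipina-2,8-dien-1-one = 6,9-epoxy-3,5,5,9-tetramethyl-4,4a,5,6,9,9a-hexahydro-1H-benzo[7]annulen-1-one; cis ring fusion, oxygen bridge anti to the cyclohexenone | CC1=CC(=O)[C@@H]2[C@H](C1)C(C)(C)[C@@H]3C=C[C@@]2(C)O3 | intermediate
7 | linear trimethylsilyl dienol ether of 6 (C1–OSiMe3, C1=C2, C3=C4) | C[Si](C)(C)OC1=CC(C)=C[C@H]2[C@@H]1[C@@]3(C)C=C[C@H](O3)C2(C)C | intermediate
8 | 7-(trimethylsilyloxy)longipina-2,8-dien-1-one, silyloxy on the C11 side | C[Si](C)(C)O[C@H]1C=C[C@@]2(C)[C@@H]3C(=O)C=C(C)[C@H]2[C@@H]3C1(C)C | intermediate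
9 | 7-hydroxylongipina-2,8-dien-1-one, hydroxyl on the C11 side; core configured as in 18 | O[C@H]1C=C[C@@]2(C)[C@@H]3C(=O)C=C(C)[C@H]2[C@@H]3C1(C)C | intermediate
10 | longipina-2,8-diene-1,7-dione; core configured as in 18 | O=C1C=C[C@@]2(C)[C@@H]3C(=O)C=C(C)[C@H]2[C@@H]3C1(C)C | intermediate
11 | exocyclic tert-butyldimethylsilyl dienol ether of 10 (C1–OSi, C1=C2, C3=CH2; C7 ketone free) | O=C1C=C[C@@]2(C)[C@@H]3C(O[Si](C)(C)C(C)(C)C)=CC(=C)[C@H]2[C@@H]3C1(C)C | intermediate
12 | catechol borate of the C7 alcohol (oxygen on the C4 side), dienol ether still in place | c1ccc2OB(O[C@@H]3C=C[C@@]4(C)[C@@H]5C(O[Si](C)(C)C(C)(C)C)=CC(=C)[C@H]4[C@@H]5C3(C)C)Oc2c1 | intermediate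
13 | 7-hydroxylongipina-2,8-dien-1-one, hydroxyl on the C4 side | O[C@@H]1C=C[C@@]2(C)[C@@H]3C(=O)C=C(C)[C@H]2[C@@H]3C1(C)C | intermediate
14 | angelic acid, (Z)-2-methylbut-2-enoic acid | C/C=C(/C)C(=O)O | starting material
15 | angelic 2,4,6-trichlorobenzoic anhydride | C/C=C(/C)C(=O)OC(=O)c1c(Cl)cc(Cl)cc1Cl | intermediate
16 | 7-angeloyloxylongipina-2,8-dien-1-one, ester on the C4 side | C/C=C(/C)C(=O)O[C@@H]1C=C[C@@]2(C)[C@@H]3C(=O)C=C(C)[C@H]2[C@@H]3C1(C)C | intermediate
17 | 7-angeloyloxy-8,9-dihydroxylongipin-2-en-1-one; 8-OH and 9-OH cis, both on the C11 side | O[C@@H]1[C@@H](OC(=O)/C(C)=C\C)C(C)(C)[C@@H]2[C@H]3C(=O)C=C(C)[C@@H]2[C@@]3(C)[C@@H]1O | intermediate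
18 | (4R,5S,7S,8S,9S,10R,11R)-7,8-bis(angeloyloxy)-9-hydroxylongipin-2-en-1-one | C/C=C(/C)C(=O)O[C@@H]1[C@@H](OC(=O)/C(C)=C\C)C(C)(C)[C@@H]2[C@H]3C(=O)C=C(C)[C@@H]2[C@@]3(C)[C@@H]1O | target

## Count and risks

Total: 9 steps (eight on the main line plus the one-step preparation of the acyl donor 15 on a side branch). Longest linear sequence: 8 steps (1 → 2 → 6 → 9 → 10 → 13 → 16 → 17 → 18).

Most likely to fail, first: step 3. The cyclobutane closure is close to thermoneutral and competes with loss of a proton from the C10 cation (C10 methyl or C11–H) and with capture at the C8 terminus of the allyl cation. The fallback sets out from 2 and changes the leaving group to a ketal whose ionisation ends in a ketone. Friedel–Crafts homo-conjugate alkylation of 2-methylfuran (BF3·OEt2, CH2Cl2, −40 °C) gives the furyl enone F3. Clauson–Kaas oxidation (Br2, MeOH, KOAc, −40 °C) gives the dimethoxydihydrofuran F4. One-pot silyl enol ether formation and Mukaiyama addition to the C10 oxocarbenium (Me3SiOTf, i-Pr2NEt, −78 °C) gives the bridged ketal F5. Its linear silyl dienol ether is then closed with BF3·OEt2, the bridge leaving as the C7 ketone with loss of methanol. This comes back to the route at 10 and bypasses 6 and 9. Its own weak point is that the ring-opened C7 oxocarbenium could instead be attacked at C9.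

Second: step 2. The furanium ion 5 may simply lose a proton to give the Friedel–Crafts product, or close to the trans-fused isomer. The fallback sets out from 2 and generates the cation from a discrete precursor without protic acid. Dry HCl (CH2Cl2, 0 °C) opens the cyclopropane to the tertiary chloride F1. LiN(i-Pr)2 and Me3SiCl (THF, −78 °C) give the cross-conjugated silyl dienol ether F2. AgBF4 (CH2Cl2, −78 °C) with 2-methylfuran then abstracts chloride and the annulation proceeds as before. This comes back at 6.

Third: step 9. Discrimination between the C8 and C9 hydroxyls rests only on the neopentylic position of C9, and the ester could migrate across the cis-diol. The fallback sets out from 17 and puts the regiocontrol on tin. Bu2SnO (PhMe, reflux, water removal) gives the stannylene acetal F6, which is acylated at rt with the mixed anhydride 15 at the tin-activated, less hindered C8 oxygen. This comes back at 18.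

Further compounds
F1 | step 2 | (S)-5-(2-chloropropan-2-yl)-3-methylcyclohex-2-en-1-one | CC1=CC(=O)C[C@H](C1)C(C)(C)Cl
F2 | step 2 | cross-conjugated trimethylsilyl dienol ether of F1 | CC1=CC(O[Si](C)(C)C)=C[C@H](C1)C(C)(C)Cl
F3 | step 3 | (S)-3-methyl-5-[2-(5-methylfuran-2-yl)propan-2-yl]cyclohex-2-en-1-one | CC1=CC(=O)C[C@H](C1)C(C)(C)c1ccc(C)o1
F4 | step 3 | 2,5-dimethoxy-2,5-dihydrofuran from F3 (mixture at the two ketal carbons) | CC1=CC(=O)C[C@H](C1)C(C)(C)C1(OC)C=CC(C)(OC)O1
F5 | step 3 | 7-methoxy-7,10-epoxy-4,10-secolongipina-2,8-dien-1-one (bridged ketal, cis ring fusion) | CC1=CC(=O)[C@@H]2[C@H](C1)C(C)(C)[C@]3(OC)C=C[C@@]2(C)O3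
F6 | step 9 | 8,9-O-dibutylstannylene acetal of 17 | CCCC[Sn]4(CCCC)O[C@@H]1[C@@H](OC(=O)/C(C)=C\C)C(C)(C)[C@@H]2[C@H]3C(=O)C=C(C)[C@@H]2[C@@]3(C)[C@@H]1O4
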